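The target is a 2S flavanone (rings A, C and B) tied through an ether oxygen from C6 of ring A to D4 of ring D, the 1,4-phenylene whose D1 carries C2 of the flavone. Because that oxygen lies between two oxygenated carbons of ring A, ring D is not coupled to it but grown on it: an aryl ethynyl ether made from 2,6-dimethoxy-4-silyloxyphenol adds across C3 and C6 of methyl coumalate and the adduct sheds CO2. This one operation forms D3–D4 and D5–D6 and fixes the para relation of ether and ester. The ester is then elaborated to the flavone, and the symmetric ring A to the chromanone.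

Key step: step 5

Remark: the flavone rings are lettered D (1,4-phenylene), E (pyranone) and F (benzo ring); benzyl bromide, [4-(benzyloxy)phenyl]boronic acid and both enantiomers of the pyridine–oxazoline ligand are taken as purchasable.

Step 1
Reactants: 1 2,6-dimethoxy-1,4-benzoquinone
Product: 2 2,6-dimethoxybenzene-1,4-diol
Conditions: Na2S2O4, EtOAc/H2O, rt, under N2
Reagents that add atoms: none
Why: Dithionite reduction of a quinone to its hydroquinone is a clean two-electron, two-proton transfer that leaves the methoxy groups untouched, and the air-sensitive diol is taken on at once.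

Step 2
Reactants: 2 2,6-dimethoxybenzene-1,4-diol
Product: 3 2,6-dimethoxy-4-[(triisopropylsilyl)oxy]phenol
Conditions: TIPSCl (1.05 equiv), imidazole, DMF, 0 °C to rt
Reagents that add atoms: chlorotri(propan-2-yl)silane (TIPSCl), CC(C)[Si](Cl)(C(C)C)C(C)C
Why: O-Silylation with the bulky chlorosilane should take place only at the C4 hydroxyl, because the C1 hydroxyl is shielded by two ortho methoxy groups.

Step 3
Reactants: 3 2,6-dimethoxy-4-[(triisopropylsilyl)oxy]phenol; 4 trichloroethylene
Product: 5 2-{[(E)-1,2-dichloroethenyl]oxy}-1,3-dimethoxy-5-[(triisopropylsilyl)oxy]benzene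
Conditions: KH (1.3 equiv), THF, 0 °C; then 4, 0 °C to rt
Reagents that add atoms: none
Why: Base turns 4 into dichloroacetylene in a chain process and the hindered phenoxide adds to this linear, unencumbered electrophile, with protonation anti to the new C–O bond giving the E dichlorovinyl ether (nucleophilic addition to a haloalkyne, formally an addition–elimination on 4), so the two ortho methoxy groups do not block ether formation.

Step 4
Reactants: 5 2-{[(E)-1,2-dichloroethenyl]oxy}-1,3-dimethoxy-5-[(triisopropylsilyl)oxy]benzene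
Product: 8 2-(ethynyloxy)-1,3-dimethoxy-5-[(triisopropylsilyl)oxy]benzene, via chloroethynyl ether 6 (not isolated), via lithium acetylide 7 (not isolated)
Conditions: n-BuLi (2.5 equiv), THF, −78 to −40 °C; then sat. aq. NH4Cl, −78 °C; used at once
Reagents that add atoms: none
Why: Vinylic lithiation and loss of LiCl give the chloroalkyne 6, chlorine–lithium exchange with the second equivalent of n-BuLi gives the acetylide 7, and protonation at low temperature releases the terminal ynol ether (dichlorovinyl ether to alkynyl ether elimination), while the silyl and methyl ethers are inert to n-BuLi at −78 °C.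

Step 5
Reactants: 8 2-(ethynyloxy)-1,3-dimethoxy-5-[(triisopropylsilyl)oxy]benzene; 9 methyl coumalate (methyl 2-oxo-2H-pyran-5-carboxylate)
Product: 11 methyl 4-{2,6-dimethoxy-4-[(triisopropylsilyl)oxy]phenoxy}benzoate, via bridged lactone 10 (not isolated)
Conditions: 9 (1.5 equiv), toluene, 110 °C, sealed tube
Reagents that add atoms: none
Why: The electron-rich alkyne and the electron-poor 2-pyranone combine in an inverse-electron-demand Diels–Alder reaction in which the terminal alkyne carbon, the nucleophilic end of the ynol ether, bonds to C6 of 9 and the oxygen-bearing carbon to C3, giving the bridged lactone 10, whose cycloreversion expels CO2 and leaves the aromatic ring. The closest known reaction type is the Diels–Alder/retro-Diels–Alder benzannulation of coumalates and other 2-pyranones with enol ethers, ynamines and alkoxyalkynes. Ring D is closed by an intermolecular [4+2] cycloaddition that forms D3–D4 and D5–D6 and is aromatised by retro-[4+2] loss of the O–C(=O) bridge. No stereocenter is formed, since the bridgehead centers of 10 disappear with CO2. The step needs para and not meta orientation of ether and ester, which should follow because C6 of 9 is the diene terminus activated by both the lactone carbonyl (through the diene) and the ester, and so pairs with the unsubstituted, most nucleophilic alkyne carbon. An aryl ynol ether has no β-hydrogen for the retro-ene fragmentation to a ketene that limits alkyl ynol ethers on heating, so it should survive the temperature of the cycloreversion.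

Step 6
Reactants: 12 2',4',6'-trihydroxyacetophenone
Product: 13 1-[2,4-bis(benzyloxy)-6-hydroxyphenyl]ethan-1-one
Conditions: BnBr (2.1 equiv), K2CO3, DMF, rt
Reagents that add atoms: benzyl bromide, BrCc1ccccc1
Why: Williamson etherification alkylates the para hydroxyl and one ortho hydroxyl, and the remaining ortho hydroxyl, locked in a hydrogen bond to the acetyl carbonyl, resists a third alkylation.

Step 7
Reactants: 11 methyl 4-{2,6-dimethoxy-4-[(triisopropylsilyl)oxy]phenoxy}benzoate; 13 1-[2,4-bis(benzyloxy)-6-hydroxyphenyl]ethan-1-one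
Product: 14 1-[2,4-bis(benzyloxy)-6-hydroxyphenyl]-3-(4-{2,6-dimethoxy-4-[(triisopropylsilyl)oxy]phenoxy}phenyl)propane-1,3-dione
Conditions: LiN(SiMe3)2 (3.5 equiv), THF, −78 °C to rt; then aq. HCl, 0 °C
Reagents that add atoms: none
Why: Crossed Claisen condensation, in which the phenoxide–enolate dianion of 13 is acylated on carbon by the non-enolisable ester 11 and immediate deprotonation of the 1,3-diketone drives the equilibrium and prevents over-reaction.

Step 8
Reactants: 14 1-[2,4-bis(benzyloxy)-6-hydroxyphenyl]-3-(4-{2,6-dimethoxy-4-[(triisopropylsilyl)oxy]phenoxy}phenyl)propane-1,3-dione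
Product: 15 5,7-bis(benzyloxy)-2-(4-{2,6-dimethoxy-4-[(triisopropylsilyl)oxy]phenoxy}phenyl)-4H-chromen-4-one
Conditions: TsOH·H2O (10 mol %), toluene, 80 °C
Reagents that add atoms: none
Why: Acid-catalysed cyclodehydration, in which the phenol adds to the enolised carbonyl remote from its own ring and water is lost to give the 4-pyranone of the flavone, under conditions too mild to cleave benzyl or triisopropylsilyl aryl ethers.

Step 9
Reactants: 15 5,7-bis(benzyloxy)-2-(4-{2,6-dimethoxy-4-[(triisopropylsilyl)oxy]phenoxy}phenyl)-4H-chromen-4-one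
Product: 16 5,7-bis(benzyloxy)-2-[4-(4-hydroxy-2,6-dimethoxyphenoxy)phenyl]-4H-chromen-4-one
Conditions: Bu4NF, AcOH, THF, 0 °C
Reagents that add atoms: none
Why: Fluoride-induced cleavage of the aryl silyl ether (desilylation) is driven by the Si–F bond, and buffering with acetic acid keeps the medium from becoming basic enough to open the flavone.

Step 10
Reactants: 16 5,7-bis(benzyloxy)-2-[4-(4-hydroxy-2,6-dimethoxyphenoxy)phenyl]-4H-chromen-4-one
Product: 18 2-[4-(3-acetyl-4-hydroxy-2,6-dimethoxyphenoxy)phenyl]-5,7-bis(benzyloxy)-4H-chromen-4-one, via difluoroboron chelate 17 (not isolated)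
Conditions: Ac2O, BF3·OEt2, ClCH2CH2Cl, 0 °C to rt; then MeOH, aq. NaOAc, 60 °C
Reagents that add atoms: acetic anhydride, CC(=O)OC(C)=O
Why: Friedel–Crafts acylation of a phloroglucinol-type position, in which the carbon ortho to the free hydroxyl is also ortho and para to the two methoxy groups, its mirror-image carbon is equivalent so only one product can form, ring D and the benzo ring of the flavone are deactivated by the chromenone carbonyl, and chelation of the new o-hydroxy ketone as the BF2 complex 17 stops a second acylation until the buffered methanolysis releases 18.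

Step 11
Reactants: 18 2-[4-(3-acetyl-4-hydroxy-2,6-dimethoxyphenoxy)phenyl]-5,7-bis(benzyloxy)-4H-chromen-4-one
Product: 20 6-{4-[5,7-bis(benzyloxy)-4-oxo-4H-chromen-2-yl]phenoxy}-5,7-dimethoxy-4H-chromen-4-one, via enaminone 19 (not isolated)
Conditions: Me2NCH(OMe)2, toluene, 95 °C; evaporate; then TsOH·H2O (1.2 equiv), CH2Cl2/EtOH, 40 °C
Reagents that add atoms: N,N-dimethylformamide dimethyl acetal, COC(OC)N(C)C
Why: Enaminone route to chromones, in which condensation of the methyl ketone with the amide acetal gives 19 and acid promotes conjugate addition of the ortho hydroxyl and loss of dimethylamine, closing the 4-pyranone.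

Step 12
Reactants: 20 6-{4-[5,7-bis(benzyloxy)-4-oxo-4H-chromen-2-yl]phenoxy}-5,7-dimethoxy-4H-chromen-4-one; 21 [4-(benzyloxy)phenyl]boronic acid
Product: 22 (2S)-2-[4-(benzyloxy)phenyl]-6-{4-[5,7-bis(benzyloxy)-4-oxo-4H-chromen-2-yl]phenoxy}-5,7-dimethoxy-2,3-dihydro-4H-chromen-4-one
Conditions: Pd(OCOCF3)2 (10 mol %), (R)-4-tert-butyl-2-(pyridin-2-yl)-4,5-dihydro-1,3-oxazole (12 mol %), NH4PF6 (30 mol %), H2O (5 equiv), ClCH2CH2Cl, 60 °C
Reagents that add atoms: none
Why: Pd-catalysed asymmetric conjugate addition of an arylboronic acid, in which transmetallation gives a cationic arylpalladium species that inserts the C2=C3 bond of the chromone and the palladium enolate is protonated by water; the tert-butyl group of the pyridine–oxazoline ligand differentiates the two faces, and the R ligand is chosen so that the aryl group is delivered to the Re face of C2, which sets 2S (the enantiomeric ligand should give 2R), while the flavone C2=C3 bond, which already carries an aryl group at its β-carbon, should not compete.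

Step 13
Reactants: 22 (2S)-2-[4-(benzyloxy)phenyl]-6-{4-[5,7-bis(benzyloxy)-4-oxo-4H-chromen-2-yl]phenoxy}-5,7-dimethoxy-2,3-dihydro-4H-chromen-4-one
Product: 23 (2S)-6-[4-(5,7-dihydroxy-4-oxo-4H-chromen-2-yl)phenoxy]-5-hydroxy-2-(4-hydroxyphenyl)-7-methoxy-2,3-dihydro-4H-chromen-4-one (CNP0269971.1)
Conditions: BCl3 (excess), C6HMe5, CH2Cl2, −78 to 0 °C; then aq. NaHCO3
Reagents that add atoms: none
Why: Lewis-acid ether cleavage, in which BCl3 removes the three benzyl groups as benzyl cations that pentamethylbenzene traps and, held in a chelate by the C4 carbonyl of the flavanone, cleaves only the methyl ether at C5 while the unchelated C7 methoxy group survives; the cold, base-free medium should leave C2 configurationally intact.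

Compound list
1 | 2,6-dimethoxy-1,4-benzoquinone | COC1=CC(=O)C=C(OC)C1=O | starting material
2 | 2,6-dimethoxybenzene-1,4-diol | COc1cc(O)cc(OC)c1O | intermediate
3 | 2,6-dimethoxy-4-[(triisopropylsilyl)oxy]phenol | COc1cc(O[Si](C(C)C)(C(C)C)C(C)C)cc(OC)c1O | intermediate
4 | trichloroethylene | ClC=C(Cl)Cl | starting material
5 | 2-{[(E)-1,2-dichloroethenyl]oxy}-1,3-dimethoxy-5-[(triisopropylsilyl)oxy]benzene | Cl/C=C(/Cl)Oc1c(OC)cc(O[Si](C(C)C)(C(C)C)C(C)C)cc1OC | intermediate
6 | 2-[(chloroethynyl)oxy]-1,3-dimethoxy-5-[(triisopropylsilyl)oxy]benzene | ClC#COc1c(OC)cc(O[Si](C(C)C)(C(C)C)C(C)C)cc1OC | intermediate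
7 | lithium {2,6-dimethoxy-4-[(triisopropylsilyl)oxy]phenoxy}acetylide | [Li]C#COc1c(OC)cc(O[Si](C(C)C)(C(C)C)C(C)C)cc1OC | intermediate
8 | 2-(ethynyloxy)-1,3-dimethoxy-5-[(triisopropylsilyl)oxy]benzene | C#COc1c(OC)cc(O[Si](C(C)C)(C(C)C)C(C)C)cc1OC | intermediate
9 | methyl coumalate (methyl 2-oxo-2H-pyran-5-carboxylate) | COC(=O)C1=COC(=O)C=C1 | starting material
10 | methyl 8-{2,6-dimethoxy-4-[(triisopropylsilyl)oxy]phenoxy}-3-oxo-2-oxabicyclo[2.2.2]octa-5,7-diene-6-carboxylate (racemic) | O=C1OC2C(C(=O)OC)=CC1C(Oc1c(OC)cc(O[Si](C(C)C)(C(C)C)C(C)C)cc1OC)=C2 | intermediate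
11 | methyl 4-{2,6-dimethoxy-4-[(triisopropylsilyl)oxy]phenoxy}benzoate | COC(=O)c1ccc(Oc2c(OC)cc(O[Si](C(C)C)(C(C)C)C(C)C)cc2OC)cc1 | intermediate
12 | 2',4',6'-trihydroxyacetophenone | CC(=O)c1c(O)cc(O)cc1O | starting material
13 | 1-[2,4-bis(benzyloxy)-6-hydroxyphenyl]ethan-1-one | CC(=O)c1c(O)cc(OCc2ccccc2)cc1OCc1ccccc1 | intermediate
14 | 1-[2,4-bis(benzyloxy)-6-hydroxyphenyl]-3-(4-{2,6-dimethoxy-4-[(triisopropylsilyl)oxy]phenoxy}phenyl)propane-1,3-dione | O=C(CC(=O)c1ccc(Oc2c(OC)cc(O[Si](C(C)C)(C(C)C)C(C)C)cc2OC)cc1)c1c(O)cc(OCc2ccccc2)cc1OCc1ccccc1 | intermediate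
15 | 5,7-bis(benzyloxy)-2-(4-{2,6-dimethoxy-4-[(triisopropylsilyl)oxy]phenoxy}phenyl)-4H-chromen-4-one | O=c1cc(-c2ccc(Oc3c(OC)cc(O[Si](C(C)C)(C(C)C)C(C)C)cc3OC)cc2)oc2cc(OCc3ccccc3)cc(OCc3ccccc3)c12 | intermediate
16 | 5,7-bis(benzyloxy)-2-[4-(4-hydroxy-2,6-dimethoxyphenoxy)phenyl]-4H-chromen-4-one | O=c1cc(-c2ccc(Oc3c(OC)cc(O)cc3OC)cc2)oc2cc(OCc3ccccc3)cc(OCc3ccccc3)c12 | intermediate
17 | difluoroboron chelate of 18 (boron bridging the phenol oxygen and the acetyl oxygen) | CC1=[O+][B-](F)(F)Oc2cc(OC)c(Oc3ccc(-c4cc(=O)c5c(OCc6ccccc6)cc(OCc6ccccc6)cc5o4)cc3)c(OC)c12 | intermediate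
18 | 2-[4-(3-acetyl-4-hydroxy-2,6-dimethoxyphenoxy)phenyl]-5,7-bis(benzyloxy)-4H-chromen-4-one | CC(=O)c1c(O)cc(OC)c(Oc2ccc(-c3cc(=O)c4c(OCc5ccccc5)cc(OCc5ccccc5)cc4o3)cc2)c1OC | intermediate
19 | 5,7-bis(benzyloxy)-2-[4-(3-[(2E)-3-(dimethylamino)prop-2-enoyl]-4-hydroxy-2,6-dimethoxyphenoxy)phenyl]-4H-chromen-4-one | CN(C)/C=C/C(=O)c1c(O)cc(OC)c(Oc2ccc(-c3cc(=O)c4c(OCc5ccccc5)cc(OCc5ccccc5)cc4o3)cc2)c1OC | intermediate
20 | 6-{4-[5,7-bis(benzyloxy)-4-oxo-4H-chromen-2-yl]phenoxy}-5,7-dimethoxy-4H-chromen-4-one | COc1cc2occc(=O)c2c(OC)c1Oc1ccc(-c2cc(=O)c3c(OCc4ccccc4)cc(OCc4ccccc4)cc3o2)cc1 | intermediate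
21 | [4-(benzyloxy)phenyl]boronic acid | OB(O)c1ccc(OCc2ccccc2)cc1 | starting material
22 | (2S)-2-[4-(benzyloxy)phenyl]-6-{4-[5,7-bis(benzyloxy)-4-oxo-4H-chromen-2-yl]phenoxy}-5,7-dimethoxy-2,3-dihydro-4H-chromen-4-one | COc1cc2c(c(OC)c1Oc1ccc(-c3cc(=O)c4c(OCc5ccccc5)cc(OCc5ccccc5)cc4o3)cc1)C(=O)C[C@@H](c1ccc(OCc3ccccc3)cc1)O2 | intermediate
23 | (2S)-6-[4-(5,7-dihydroxy-4-oxo-4H-chromen-2-yl)phenoxy]-5-hydroxy-2-(4-hydroxyphenyl)-7-methoxy-2,3-dihydro-4H-chromen-4-one | COc1cc2c(c(O)c1Oc1ccc(-c3cc(=O)c4c(O)cc(O)cc4o3)cc1)C(=O)C[C@@H](c1ccc(O)cc1)O2 | target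

Total step count: 13. Longest linear sequence: 12 steps (steps 1 to 5 and 7 to 13); step 6 is a one-step side branch.

Steps most likely to fail

Step 5. Thermal oligomerisation or adventitious hydration of the ynol ether may outrun the cycloaddition, or the orientation of addition may erode towards the meta benzoate. The fallback gives up the ring construction and makes the diaryl ether bond directly: setting out from phenol 3, a Chan–Lam coupling with [4-(methoxycarbonyl)phenyl]boronic acid (Cu(OAc)2, pyridine, 4 Å molecular sieves, CH2Cl2, air, rt) would give benzoate 11 and rejoin the route there; it makes no compound outside the list (F0).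

Step 10. The Lewis acid may strip benzyl groups from the flavone, above all the one peri to its carbonyl, or acylation may stop at the aryl acetate. The fallback introduces the acetyl group without a Lewis acid: setting out from phenol 16, bromination with N-bromosuccinimide (CH2Cl2, −78 °C) at the same activated carbon would give 5,7-bis(benzyloxy)-2-[4-(3-bromo-4-hydroxy-2,6-dimethoxyphenoxy)phenyl]-4H-chromen-4-one F1. Stille coupling with tributyl(1-ethoxyvinyl)stannane (PdCl2(PPh3)2, toluene, 90 °C) would give the enol ether 5,7-bis(benzyloxy)-2-{4-[3-(1-ethoxyethenyl)-4-hydroxy-2,6-dimethoxyphenoxy]phenyl}-4H-chromen-4-one F2. Dilute aqueous HCl in THF would hydrolyse it to acetophenone 18, where the route is rejoined.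

Step 12. Insertion into the hindered, electron-rich chromone may be slow, so that protodeboronation consumes the boronic acid, or facial discrimination may be incomplete. The fallback builds ring C from a chalcone and separates enantiomers: setting out from acetophenone 18, Claisen–Schmidt condensation with 4-(benzyloxy)benzaldehyde (KOH, EtOH/THF, rt) would give the chalcone (2E)-1-(3-{4-[5,7-bis(benzyloxy)-4-oxo-4H-chromen-2-yl]phenoxy}-6-hydroxy-2,4-dimethoxyphenyl)-3-[4-(benzyloxy)phenyl]prop-2-en-1-one F3. Intramolecular oxa-Michael addition (NaOAc, EtOH, reflux) would give the racemic flavanone rac-2-[4-(benzyloxy)phenyl]-6-{4-[5,7-bis(benzyloxy)-4-oxo-4H-chromen-2-yl]phenoxy}-5,7-dimethoxy-2,3-dihydro-4H-chromen-4-one F4. Preparative chromatography on a chiral stationary phase would deliver the 2S enantiomer 22, where the route is rejoined.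

Further compounds
F0 | step 5 | none | none
F1 | step 10 | 5,7-bis(benzyloxy)-2-[4-(3-bromo-4-hydroxy-2,6-dimethoxyphenoxy)phenyl]-4H-chromen-4-one | Oc1cc(OC)c(Oc2ccc(-c3cc(=O)c4c(OCc5ccccc5)cc(OCc5ccccc5)cc4o3)cc2)c(OC)c1Br
F2 | step 10 | 5,7-bis(benzyloxy)-2-{4-[3-(1-ethoxyethenyl)-4-hydroxy-2,6-dimethoxyphenoxy]phenyl}-4H-chromen-4-one | CCOC(=C)c1c(O)cc(OC)c(Oc2ccc(-c3cc(=O)c4c(OCc5ccccc5)cc(OCc5ccccc5)cc4o3)cc2)c1OC
F3 | step 12 | (2E)-1-(3-{4-[5,7-bis(benzyloxy)-4-oxo-4H-chromen-2-yl]phenoxy}-6-hydroxy-2,4-dimethoxyphenyl)-3-[4-(benzyloxy)phenyl]prop-2-en-1-one | O=C(/C=C/c1ccc(OCc2ccccc2)cc1)c1c(O)cc(OC)c(Oc2ccc(-c3cc(=O)c4c(OCc5ccccc5)cc(OCc5ccccc5)cc4o3)cc2)c1OC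
F4 | step 12 | rac-2-[4-(benzyloxy)phenyl]-6-{4-[5,7-bis(benzyloxy)-4-oxo-4H-chromen-2-yl]phenoxy}-5,7-dimethoxy-2,3-dihydro-4H-chromen-4-one | COc1cc2c(c(OC)c1Oc1ccc(-c3cc(=O)c4c(OCc5ccccc5)cc(OCc5ccccc5)cc4o3)cc1)C(=O)CC(c1ccc(OCc3ccccc3)cc1)O2
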